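(The numbers in the tables were computed on assumed constants, and the scatter is random.)

A one-way product cannot shrink while the starting material it came from grows back, yet in the autumn run target falls from 24.8% at 10.0 s to 13.3% at 120 s as starting material climbs from 75.0% to 86.1%.

| flask | starting material | partner | second substrate | temperature | remark | time |
|---|---|---|---|---|---|---|
| autumn | 0.37 M | 0.259 M | 0.74 M | 25 °C | run made earlier |  |
| dawn | 0.37 M | 0.39 M | 0.74 M | 25 °C | run made earlier |  |
| alpha | 0.37 M | 0.259 M | 0.740 M | 25 °C | everything together at the start | 3.0 min |
| gamma | 0.37 M | 0.259 M (fed, over 2.5 min) | 0.740 M |  | the addition at −5 °C, then warmed to 25 °C; the feed brings no volume worth counting | 3.0 min |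
| beta | 0.37 M | 0.259 M (fed, over 2.5 min) | 0.740 M | 25 °C | all else is in the flask from the start; the feed brings no volume worth counting | 3.0 min |
| zeta | 0.37 M (fed, over 2.5 min) | 0.259 M | 0.740 M | 25 °C | all else is in the flask from the start; the feed brings no volume worth counting | 3.0 min |

| run | time / s | target / % | starting material / % |
|---|---|---|---|
| autumn | 10.0 | 24.8 | 75.0 |
| autumn | 15.0 | 24.5 | 75.7 |
| autumn | 30.0 | 22.5 | 77.3 |
| autumn | 50.0 | 20.2 | 80.5 |
| autumn | 60.0 | 18.3 | 81.5 |
| autumn | 80.0 | 17.2 | 83.5 |
| autumn | 120 | 13.3 | 86.1 |
| dawn | 10.0 | 34.3 | 66.2 |
| dawn | 15.0 | 33.3 | 67.0 |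
| dawn | 25.0 | 31.6 | 67.7 |
| dawn | 30.0 | 30.5 | 70.0 |
| dawn | 40.0 | 27.9 | 70.6 |
| dawn | 50.0 | 28.0 | 72.6 |

(standard deviation of a reading: 0.5 percentage points)

- a reading or a percentage of target counts all its forms, free or not
- the earlier runs do not show what temperature does; that part of a forecast is a guess

- which flask leads in amount of target, in percent of the starting material charged ("all alike" within 1.5 percentage points) (alpha / gamma / beta / zeta / all alike)
- how much target is there at the end, in percent of the starting material charged: alpha
- how much target is there at the end, in percent of the starting material charged: gamma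
- how much target is there at the end, in percent of the starting material charged: beta
- how much target is there at the end, in percent of the starting material charged: zeta

Two chemists read these runs differently. The first holds that target fades by itself at a steady proportion per minute, 0.340 min⁻¹ from the autumn readings, which carries alpha to 9.47%, and since a fed flask merely makes its target later, it puts beta and zeta level at 14.9%.

The second holds that target is a store in balance with free partner, and that free partner is what leaks away. Her first round takes free partner at 10.0 s as charge minus target, 0.167 M, which gives a ratio of 1.98 M⁻¹ for autumn and 1.97 M⁻¹ for dawn, though the partner charges differ. Going round again, that ratio puts free partner in the autumn run at 0.0781 M by 120 s, so she reckons 0.132 M of partner as lost from both free partner and target, an estimated leak of 0.00894 s⁻¹ on free partner. Put back into the first 10.0 s, this lowers her free partner to 0.152 M and yields, as a reading from scattered autumn values, 2.17 M⁻¹, the holding ratio, target divided by starting material and by free partner, an apparent equilibrium constant with every form of target counted.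

The forecast stands on her side, with a ratio of 2.2 per molar of its own and the ground “Bound partner appears protected”. It gives alpha 9.7%, beta 15.2%, zeta 7.8% and gamma 20%, between 15.5% and 25% since temperature is a guess, so gamma leads.

The flasks end at alpha 9.85%, gamma 21.4%, beta 15.1% and zeta 7.81%, so gamma leads.

    starting material + partner ⇌ target (K = 1.20 M⁻¹, k = 0.470 M⁻¹ s⁻¹, Ea = 62.0 kJ mol⁻¹, ΔH = 18.0 kJ mol⁻¹)
    second substrate + partner ⇌ second product (K = 64.0 M⁻¹, k = 0.0170 M⁻¹ s⁻¹, Ea = 58.0 kJ mol⁻¹, ΔH = 40.0 kJ mol⁻¹)
    second substrate + target ⇌ idle adduct, settled at all times (K = 1.30 M⁻¹, ΔH = −5.00 kJ mol⁻¹)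
    (constants at 25 °C)

The fading view fails on zeta, where its 14.9% stands above the flask's 7.81%, but for alpha, charged everything together like autumn, its 9.47% lies beside 9.85%. Gamma ends with partner at 46.4% of its charge, and the holding ratio turns that into a target share of 20.7%. The neighbour of gamma charged with 1.0 M of partner ends with 58.4% of it, for which the ratio gives 55.9%, and that flask holds 53.0% of target.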